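**Abbreviations:** TBS = tert-butyldimethylsilyl; TBSO = tert-butyldimethylsilyloxy; HFIP = 1,1,1,3,3,3-hexafluoropropan-2-ol.

## Retrosynthetic overview

1. Locants: cyclohexene ring D is C1(CH3)=C2H–C3H(ring A)–C4H(C(=O)–ring C)–C5H(ring B)–C6H2, with ring A = 2-hydroxy-5-styrylphenyl, ring B = 2,4-dihydroxyphenyl and ring C = the 2,4-dihydroxyphenyl of the ketone. The last disconnections are the six O–Si bonds and the stilbene C–C bond (Heck).
2. Key disconnection: C2–C3 and C5–C6 together, a [3+3] annulation of the unit C6–C1(CH3)=C2, brought in as (E)-2-methyl-1,3-bis(trimethylsilyl)propene, onto C3–C4–C5 held in a (2R)-3-aroyl-2-aryl-2H-chromene. The chromene ring oxygen is the ring A phenol oxygen bonded to C5, a bond the target does not contain.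
3. Enabling feature: ring A has its OH ortho to the carbon bound to C3, C5 is benzylic to the electron-rich ring B, and C4 carries the acyl group. Tying O(ring A) to C5 makes C3 the β-carbon of an enone (first electrophile) and C5 a p-oxygenated benzylic ether carbon (second electrophile); the C5 stereocentre directs C3 and C4 before it is erased and rebuilt.
4. The chromene comes from 5-bromosalicylaldehyde and a cinnamaldehyde by organocatalytic oxa-Michael/aldol condensation (the only external source of chirality); ring C is added as an aryl Grignard reagent and the carbinol is oxidized.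
5. Ring order: pyran ring (step 3), then ring D, closed while the pyran ring opens (step 8); rings A, B and C are bought.

Key step: step 8

Remark: the (S)-diarylprolinol silyl ether is assumed, by the usual iminium shielding model, to give the (2R)-chromene; if the sense proved opposite, the antipodal catalyst would be used.

## Route

Step 1
Reactants: 1 2,4-dihydroxybenzaldehyde
Product: 2 2,4-bis(TBSO)benzaldehyde
Conditions: TBSCl (2.3 equiv), imidazole, DMF, rt
Reagents that add atoms: tert-butyldimethylsilyl chloride, CC(C)(C)[Si](C)(C)Cl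
Why: Silyl ether formation masks both phenols as groups that should survive the organometallic and Lewis acid steps and fall off together with fluoride at the end.

Step 2
Reactants: 2 2,4-bis(TBSO)benzaldehyde
Product: 3 (E)-3-[2,4-bis(TBSO)phenyl]prop-2-enal
Conditions: Ph3P=CHCHO (1.2 equiv), toluene, 80 °C
Reagents that add atoms: (triphenylphosphoranylidene)acetaldehyde, O=CC=P(c1ccccc1)(c1ccccc1)c1ccccc1
Why: Wittig reaction with a stabilized ylide should give the (E)-cinnamaldehyde.

Step 3
Reactants: 4 5-bromo-2-hydroxybenzaldehyde; 3 (E)-3-[2,4-bis(TBSO)phenyl]prop-2-enal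
Product: 5 (2R)-6-bromo-2-[2,4-bis(TBSO)phenyl]-2H-chromene-3-carbaldehyde
Conditions: (S)-α,α-diphenylprolinol trimethylsilyl ether (20 mol%), 2-nitrobenzoic acid (20 mol%), 4 Å molecular sieves, toluene, rt
Reagents that add atoms: none
Why: Domino oxa-Michael/aldol condensation under iminium–enamine catalysis, in which the phenol adds to the iminium β-carbon on the face opposite the diphenyl(silyloxy)methyl group (this sets C2) and the enamine then condenses with the aryl aldehyde to close the pyran ring.

Step 4
Reactants: 6 4-bromobenzene-1,3-diol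
Product: 7 1-bromo-2,4-bis(TBSO)benzene
Conditions: TBSCl (2.3 equiv), imidazole, DMF, rt
Reagents that add atoms: tert-butyldimethylsilyl chloride, CC(C)(C)[Si](C)(C)Cl
Why: Silyl ether formation as in step 1 prepares the ring C donor.

Step 5
Reactants: 7 1-bromo-2,4-bis(TBSO)benzene; 5 (2R)-6-bromo-2-[2,4-bis(TBSO)phenyl]-2H-chromene-3-carbaldehyde
Product: 9 [(2S)-6-bromo-2-[2,4-bis(TBSO)phenyl]-2H-chromen-3-yl][2,4-bis(TBSO)phenyl]methanol (both carbinol epimers; C2 arranged in space as in 5), via aryl Grignard reagent 8 (not isolated)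
Conditions: 7, Mg, LiCl, THF, rt; then 5, −78 to −20 °C; then H2O
Reagents that add atoms: none
Why: Grignard 1,2-addition to the aldehyde should be faster than conjugate addition or attack on the aryl bromide, and the uncontrolled carbinol centre is removed in step 6.

Step 6
Reactants: 9 the chromenyl carbinol
Product: 10 [(2R)-6-bromo-2-[2,4-bis(TBSO)phenyl]-2H-chromen-3-yl][2,4-bis(TBSO)phenyl]methanone
Conditions: activated MnO2 (excess), CH2Cl2, rt
Reagents that add atoms: none
Why: MnO2 oxidation of an alcohol that is both allylic and benzylic should give the enone under neutral conditions that leave the C2 stereocentre untouched.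

Step 7
Reactants: 11 trimethyl(2-methylprop-2-en-1-yl)silane
Product: 13 (E)-2-methyl-1,3-bis(trimethylsilyl)prop-1-ene, via lithiated allylsilane 12 (not isolated)
Conditions: s-BuLi, TMEDA, THF, −78 to −30 °C; then Me3SiCl, −78 °C to rt
Reagents that add atoms: chlorotrimethylsilane, C[Si](C)(C)Cl
Why: Metalation of the allylsilane at the silicon-bearing carbon followed by silylation of the allyl anion at its unsubstituted terminus (γ-silylation) should give the 1,3-disilylpropene with the bulky groups trans.

Step 8
Reactants: 10 the (2R)-3-aroyl-2-aryl-2H-chromene; 13 (E)-2-methyl-1,3-bis(trimethylsilyl)prop-1-ene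
Product: 16 [(1R,2R,6S)-2-(5-bromo-2-hydroxyphenyl)-6-[2,4-bis(TBSO)phenyl]-4-methylcyclohex-3-en-1-yl][2,4-bis(TBSO)phenyl]methanone, via titanium enolate 14 (not isolated), via chromanyl ketone 15 (not isolated)
Conditions: TiCl4 (2.2 equiv), CH2Cl2, −78 °C; then HFIP (3 equiv), −78 to −20 °C; then H2O
Reagents that add atoms: none
Why: Proposed new method: TiCl4 bound to the ketone of 10 should trigger Hosomi–Sakurai conjugate addition of the silyl-bearing vinylic carbon of 13 to chromene C4, anti to the pseudo-axial C2 aryl group, with loss of the allylic Me3Si group to give titanium enolate 14, which HFIP protonates anti to the new C4 substituent to give chromanyl ketone 15 with the aroyl group equatorial. TiCl4 then ionizes the C2–O bond of 15, a 2,4-bis(silyloxy)benzyl aryl ether, and the 1,1-disubstituted alkene of the new allylsilane captures the benzylic cation in a 6-endo-trig closure, the β-silyl cation losing its Me3Si group so that the double bond can only lie between the methyl-bearing carbon and the carbon that was bonded first. The closest known reaction types are the conjugate Sakurai allylation of enones, the twofold electrophilic substitution of 1,3-disilylpropenes and allylsilane-terminated cationic cyclization; their combination with opening of a 2H-chromene is new. Stereocontrol: the chromene C2 centre sets target C3 (anti addition), protonation and thermodynamics set target C4, and the erased centre is rebuilt as target C5 through a chair in which the C4–H bond eclipses the cation plane (allylic 1,3-strain) and ring A, the aroyl group and ring B are all equatorial, which gives the all-trans array. The step needs conjugate addition to be faster than heterolysis of the allylic C2–O bond of 10 (carbonyl complexation at −78 °C, no protic additive until 10 is consumed) and cation capture to be faster than loss of the C4 proton (an intramolecular and strongly nucleophilic allylsilane).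

Step 9
Reactants: 17 3,5-dihydroxybenzaldehyde
Product: 18 3,5-bis(TBSO)benzaldehyde
Conditions: TBSCl (2.3 equiv), imidazole, DMF, rt
Reagents that add atoms: tert-butyldimethylsilyl chloride, CC(C)(C)[Si](C)(C)Cl
Why: Silyl ether formation as in step 1 gives the same protecting group on the stilbene half.

Step 10
Reactants: 18 3,5-bis(TBSO)benzaldehyde
Product: 19 1-ethenyl-3,5-bis(TBSO)benzene
Conditions: Ph3PCH3Br, n-BuLi, THF, 0 °C; then 18, 0 °C to rt
Reagents that add atoms: methyltriphenylphosphonium bromide, C[P+](c1ccccc1)(c1ccccc1)c1ccccc1.[Br-]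
Why: Wittig methylenation with the preformed non-stabilized ylide should convert the aldehyde into the styrene without touching the aryl silyl ethers.

Step 11
Reactants: 16 the bromophenol cyclohexenyl ketone; 19 1-ethenyl-3,5-bis(TBSO)benzene
Product: 20 [(1R,2R,6S)-2-[5-[(E)-2-[3,5-bis(TBSO)phenyl]ethenyl]-2-hydroxyphenyl]-6-[2,4-bis(TBSO)phenyl]-4-methylcyclohex-3-en-1-yl][2,4-bis(TBSO)phenyl]methanone
Conditions: Pd(OAc)2 (5 mol%), P(o-tol)3 (12 mol%), Et3N, DMF, 100 °C
Reagents that add atoms: none
Why: Mizoroki–Heck reaction, in which zerovalent palladium inserts into the only aryl bromide and syn-insertion of the terminal styrene followed by syn β-hydride elimination should give the (E)-stilbene, the trisubstituted ring alkene being too hindered to insert.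

Step 12
Reactants: 20 the hexasilylated stilbene
Product: 21 (2,4-dihydroxyphenyl)[(1R,2R,6S)-6-(2,4-dihydroxyphenyl)-2-[5-[(E)-2-(3,5-dihydroxyphenyl)ethenyl]-2-hydroxyphenyl]-4-methylcyclohex-3-en-1-yl]methanone
Conditions: TBAF (7 equiv), AcOH (7 equiv), THF, 0 °C to rt, under argon
Reagents that add atoms: none
Why: Buffered fluoride should cleave all six aryl silyl ethers while sparing the stilbene, the ketone and the ring alkene, and the only epimerizable centre (the acyl-bearing carbon) already has the thermodynamically preferred all-trans arrangement.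

## Compound list

1 | 2,4-dihydroxybenzaldehyde | O=Cc1ccc(O)cc1O | starting material
2 | 2,4-bis(tert-butyldimethylsilyloxy)benzaldehyde | O=Cc1ccc(O[Si](C)(C)C(C)(C)C)cc1O[Si](C)(C)C(C)(C)C | intermediate
3 | (E)-3-[2,4-bis(TBSO)phenyl]prop-2-enal | O=C/C=C/c1ccc(O[Si](C)(C)C(C)(C)C)cc1O[Si](C)(C)C(C)(C)C | intermediate
4 | 5-bromo-2-hydroxybenzaldehyde | O=Cc1cc(Br)ccc1O | starting material
5 | (2R)-6-bromo-2-[2,4-bis(TBSO)phenyl]-2H-chromene-3-carbaldehyde | Brc1ccc2O[C@H](c3ccc(O[Si](C)(C)C(C)(C)C)cc3O[Si](C)(C)C(C)(C)C)C(C=O)=Cc2c1 | intermediate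
6 | 4-bromobenzene-1,3-diol | Oc1ccc(Br)c(O)c1 | starting material
7 | 1-bromo-2,4-bis(TBSO)benzene | Brc1ccc(O[Si](C)(C)C(C)(C)C)cc1O[Si](C)(C)C(C)(C)C | intermediate
8 | [2,4-bis(TBSO)phenyl]magnesium bromide | Br[Mg]c1ccc(O[Si](C)(C)C(C)(C)C)cc1O[Si](C)(C)C(C)(C)C | intermediate (not isolated)
9 | [(2S)-6-bromo-2-[2,4-bis(TBSO)phenyl]-2H-chromen-3-yl][2,4-bis(TBSO)phenyl]methanol, both carbinol epimers | Brc1ccc2O[C@H](c3ccc(O[Si](C)(C)C(C)(C)C)cc3O[Si](C)(C)C(C)(C)C)C(C(O)c3ccc(O[Si](C)(C)C(C)(C)C)cc3O[Si](C)(C)C(C)(C)C)=Cc2c1 | intermediate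
10 | [(2R)-6-bromo-2-[2,4-bis(TBSO)phenyl]-2H-chromen-3-yl][2,4-bis(TBSO)phenyl]methanone | Brc1ccc2O[C@H](c3ccc(O[Si](C)(C)C(C)(C)C)cc3O[Si](C)(C)C(C)(C)C)C(C(=O)c3ccc(O[Si](C)(C)C(C)(C)C)cc3O[Si](C)(C)C(C)(C)C)=Cc2c1 | intermediate
11 | trimethyl(2-methylprop-2-en-1-yl)silane | C=C(C)C[Si](C)(C)C | starting material
12 | [2-methyl-1-(trimethylsilyl)prop-2-en-1-yl]lithium | [Li]C(C(C)=C)[Si](C)(C)C | intermediate (not isolated)
13 | (E)-2-methyl-1,3-bis(trimethylsilyl)prop-1-ene | C[Si](C)(C)/C=C(\C)C[Si](C)(C)C | intermediate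
14 | trichlorotitanium enolate of 15 (exocyclic enolate, 2,4-trans chroman, silyl-bearing carbon as formed) | C=C(C)C([Si](C)(C)C)[C@H]1c2cc(Br)ccc2O[C@H](c2ccc(O[Si](C)(C)C(C)(C)C)cc2O[Si](C)(C)C(C)(C)C)C1=C(O[Ti](Cl)(Cl)Cl)c1ccc(O[Si](C)(C)C(C)(C)C)cc1O[Si](C)(C)C(C)(C)C | intermediate (not isolated)
15 | [(2S,3S,4R)-6-bromo-2-[2,4-bis(TBSO)phenyl]-4-[2-methyl-1-(trimethylsilyl)prop-2-en-1-yl]-3,4-dihydro-2H-chromen-3-yl][2,4-bis(TBSO)phenyl]methanone (2,3-trans, 3,4-cis; silyl-bearing carbon as formed) | C=C(C)C([Si](C)(C)C)[C@H]1c2cc(Br)ccc2O[C@H](c2ccc(O[Si](C)(C)C(C)(C)C)cc2O[Si](C)(C)C(C)(C)C)[C@H]1C(=O)c1ccc(O[Si](C)(C)C(C)(C)C)cc1O[Si](C)(C)C(C)(C)C | intermediate (not isolated)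
16 | [(1R,2R,6S)-2-(5-bromo-2-hydroxyphenyl)-6-[2,4-bis(TBSO)phenyl]-4-methylcyclohex-3-en-1-yl][2,4-bis(TBSO)phenyl]methanone | CC1=C[C@@H](c2cc(Br)ccc2O)[C@H](C(=O)c2ccc(O[Si](C)(C)C(C)(C)C)cc2O[Si](C)(C)C(C)(C)C)[C@@H](c2ccc(O[Si](C)(C)C(C)(C)C)cc2O[Si](C)(C)C(C)(C)C)C1 | intermediate
17 | 3,5-dihydroxybenzaldehyde | O=Cc1cc(O)cc(O)c1 | starting material
18 | 3,5-bis(TBSO)benzaldehyde | O=Cc1cc(O[Si](C)(C)C(C)(C)C)cc(O[Si](C)(C)C(C)(C)C)c1 | intermediate
19 | 1-ethenyl-3,5-bis(TBSO)benzene | C=Cc1cc(O[Si](C)(C)C(C)(C)C)cc(O[Si](C)(C)C(C)(C)C)c1 | intermediate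
20 | [(1R,2R,6S)-2-[5-[(E)-2-[3,5-bis(TBSO)phenyl]ethenyl]-2-hydroxyphenyl]-6-[2,4-bis(TBSO)phenyl]-4-methylcyclohex-3-en-1-yl][2,4-bis(TBSO)phenyl]methanone | CC1=C[C@@H](c2cc(/C=C/c3cc(O[Si](C)(C)C(C)(C)C)cc(O[Si](C)(C)C(C)(C)C)c3)ccc2O)[C@H](C(=O)c2ccc(O[Si](C)(C)C(C)(C)C)cc2O[Si](C)(C)C(C)(C)C)[C@@H](c2ccc(O[Si](C)(C)C(C)(C)C)cc2O[Si](C)(C)C(C)(C)C)C1 | intermediate
21 | (2,4-dihydroxyphenyl)[(1R,2R,6S)-6-(2,4-dihydroxyphenyl)-2-[5-[(E)-2-(3,5-dihydroxyphenyl)ethenyl]-2-hydroxyphenyl]-4-methylcyclohex-3-en-1-yl]methanone | CC1=C[C@@H](c2cc(/C=C/c3cc(O)cc(O)c3)ccc2O)[C@H](C(=O)c2ccc(O)cc2O)[C@@H](c2ccc(O)cc2O)C1 | target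

## Summary

Total step count: 12.
Longest linear sequence: 8 steps (steps 1, 2, 3, 5, 6, 8, 11, 12; compounds 1 → 2 → 3 → 5 → 9 → 10 → 16 → 20 → 21).

## Steps most likely to fail

**Step 8 (Proposed new method).** Several processes could divert it:
- Heterolysis of the allylic C2–O bond of 10 before conjugate addition, which would erode the enantiomeric purity and let the silane attack the wrong terminus (alkene regioisomer).
- β-Elimination of enolate 14, or proton loss from the cation, to an enone, whose closure through a planar acyl-bearing carbon would control the ring B centre poorly.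
- Protodesilylation of the allylsilane in the protic second stage.
- A mismatched silyl-bearing carbon in 15, which would slow the chair closure.

Fallback, setting out from 10 and 13 and returning at 16: the cascade is given up for two separate known operations. The TiCl4-mediated conjugate Sakurai addition is quenched with water at −78 °C and chromanyl ketone 15 is isolated. Its acyl-bearing centre is equilibrated with DBU if needed. The ring is then closed in a separate allylsilane-terminated cationic cyclization (TfOH 10 mol%, HFIP/CH2Cl2, −20 °C). No compound outside the list is made (F0).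

**Step 3.** Iminium formation and oxa-Michael addition may be slow with the electron-rich, ortho-substituted enal, and a reversible oxa-Michael step may lower the enantioselectivity.

Fallback, setting out from 4 and 3 and returning at 5: condensation with an achiral amine (pyrrolidine, benzoic acid, toluene, rt) should give racemic 6-bromo-2-[2,4-bis(TBSO)phenyl]-2H-chromene-3-carbaldehyde F1. Its enantiomers are separated by preparative chromatography on a chiral stationary phase, so resolution replaces asymmetric catalysis.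

**Step 11.** Oxidative addition into the electron-rich bromophenol may be slow, and aryl silyl ethers may be lost at 100 °C in the presence of amine.

Fallback, setting out from 19 and returning at 20: cross-metathesis of 19 with vinylboronic acid pinacol ester (second-generation Grubbs catalyst, CH2Cl2, 40 °C) should give 2-[(E)-2-[3,5-bis(TBSO)phenyl]ethenyl]-4,4,5,5-tetramethyl-1,3,2-dioxaborolane F2. F2 is joined to 16 by Suzuki–Miyaura coupling (Pd(dppf)Cl2, K3PO4, dioxane/H2O, 70 °C), so the polarity of the coupling partners is reversed.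

## Further compounds

F0 | step 8 | none | none
F1 | step 3 | racemic 6-bromo-2-[2,4-bis(TBSO)phenyl]-2H-chromene-3-carbaldehyde | Brc1ccc2OC(c3ccc(O[Si](C)(C)C(C)(C)C)cc3O[Si](C)(C)C(C)(C)C)C(C=O)=Cc2c1
F2 | step 11 | 2-[(E)-2-[3,5-bis(TBSO)phenyl]ethenyl]-4,4,5,5-tetramethyl-1,3,2-dioxaborolane | CC1(C)OB(/C=C/c2cc(O[Si](C)(C)C(C)(C)C)cc(O[Si](C)(C)C(C)(C)C)c2)OC1(C)C
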